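**Retrosynthetic overview**

- Ring A (C1 aroyl, C2 OH, C3 H, C4 OMe, C5 arylpropyl, C6 H) carries oxygen on the ketone carbon, on C2 and on C4, that is on alternate carbons, so it is read as a folded triketide chain that ends in an aldehyde carbon, C6.
- Key disconnection: the C1–C6 bond of ring A. A 1,3,5-triketone with the C6 aldehyde masked as a dimethyl acetal is closed by a silyl-triflate-triggered aldol-type addition and aromatises by loss of methanol. Ring A is the only ring formed; the two outer benzene rings are bought.
- The triketone is cut at C3–C4 into the dianion of an aryl butane-1,3-dione (aryl ketone and C1–C3) and an N-methoxy-N-methylamide (C4–C6 with the arylpropyl chain); the amide comes from alkylation of methyl 3,3-dimethoxypropanoate with an arylpropyl iodide.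
- After ring closure the C4 hydroxyl is methylated selectively (the C2 hydroxyl is chelated to the ketone) and both benzyl ethers are removed by hydrogenolysis.

Key step: step 7

Assumption: 4'-(benzyloxy)acetophenone is taken as a purchasable starting material; the α-branched ester, amide and triketone are carried as racemates because their single stereocentre becomes an aromatic carbon in the key step; β-dicarbonyl compounds are drawn as keto tautomers. Ring-A labels C1–C6 are used throughout.

**Route**

Step 1
Reactants: 1 4'-(benzyloxy)acetophenone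
Product: 2 1-[4-(benzyloxy)phenyl]butane-1,3-dione
Conditions: NaH (2.5 equiv), EtOAc (5 equiv), THF, 0 °C → reflux; then 1 M HCl
Reagents that add atoms: ethyl acetate, CCOC(C)=O
Why: Crossed Claisen condensation in which the sodium enolate of the aryl methyl ketone is acylated by ethyl acetate and the product is held as its stable diketonate until acidification.

Step 2
Reactants: 3 3-(4-hydroxyphenyl)propan-1-ol
Product: 4 3-[4-(benzyloxy)phenyl]propan-1-ol
Conditions: BnBr (1.05 equiv), K2CO3 (1.5 equiv), acetone, reflux
Reagents that add atoms: benzyl bromide, BrCc1ccccc1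
Why: Williamson ether synthesis that is chemoselective because K2CO3 ionises the phenol but not the aliphatic alcohol.

Step 3
Reactants: 4 3-[4-(benzyloxy)phenyl]propan-1-ol
Product: 5 1-(benzyloxy)-4-(3-iodopropyl)benzene
Conditions: PPh3, I2, imidazole, CH2Cl2, 0 °C → rt
Reagents that add atoms: iodine, II
Why: Appel-type iodination in which the primary alcohol is activated as an alkoxyphosphonium ion and displaced by iodide in an SN2 step that leaves the benzyl ether untouched.

Step 4
Reactants: 5 1-(benzyloxy)-4-(3-iodopropyl)benzene; 6 methyl 3,3-dimethoxypropanoate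
Product: 8 racemic methyl 5-[4-(benzyloxy)phenyl]-2-(dimethoxymethyl)pentanoate, via lithium ester enolate 7 (not isolated)
Conditions: 6, LiN(i-Pr)2 (1.05 equiv), THF, −78 °C; then 5 (0.9 equiv), DMPU, −78 → −30 °C
Reagents that add atoms: none
Why: SN2 alkylation of a lithium ester enolate by a primary iodide, run cold with DMPU so that the enolate is alkylated before it can lose methoxide; the new stereocentre forms as a racemate and is erased in step 7.

Step 5
Reactants: 8 racemic methyl 5-[4-(benzyloxy)phenyl]-2-(dimethoxymethyl)pentanoate
Product: 9 racemic 5-[4-(benzyloxy)phenyl]-2-(dimethoxymethyl)-N-methoxy-N-methylpentanamide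
Conditions: MeNH(OMe)·HCl (1.5 equiv), i-PrMgCl (3.0 equiv), THF, −20 → 0 °C
Reagents that add atoms: N,O-dimethylhydroxylamine hydrochloride, CNOC.Cl
Why: Direct ester aminolysis by the chloromagnesium amide of N,O-dimethylhydroxylamine, a nucleophilic acyl substitution that the acetal and the benzyl ether tolerate.

Step 6
Reactants: 2 1-[4-(benzyloxy)phenyl]butane-1,3-dione; 9 racemic 5-[4-(benzyloxy)phenyl]-2-(dimethoxymethyl)-N-methoxy-N-methylpentanamide
Product: 11 racemic 1,9-bis[4-(benzyloxy)phenyl]-6-(dimethoxymethyl)nonane-1,3,5-trione, via dilithium dienolate 10 (not isolated)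
Conditions: 2, LiN(i-Pr)2 (2.2 equiv), THF, −78 → 0 °C; then 9 (0.8 equiv), −78 → 0 °C; AcOH quench at −78 °C
Reagents that add atoms: none
Why: Claisen-type acylation of a β-diketone dianion at its terminal carbon (C3) forms the C3–C4 bond, and the chelated tetrahedral adduct of the N-methoxy-N-methylamide holds back the ketone until the quench, so that neither over-addition nor proton transfer from product to dianion can occur.

Step 7
Reactants: 11 racemic 1,9-bis[4-(benzyloxy)phenyl]-6-(dimethoxymethyl)nonane-1,3,5-trione
Product: 14 [4-(benzyloxy)phenyl]{5-[3-(4-(benzyloxy)phenyl)propyl]-2,4-dihydroxyphenyl}methanone, via bis(trimethylsilyl) dienol ether 12 (not isolated), via bis(trimethylsilyl) aryl ether 13 (not isolated)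
Conditions: i-Pr2NEt (4 equiv), Me3SiOTf (2.2 equiv), CH2Cl2 (0.01 M), −78 °C; then Me3SiOTf (2.3 equiv), −78 → 0 °C; then 1 M HCl, THF, rt
Reagents that add atoms: none
Why: The first portion of Me3SiOTf with i-Pr2NEt caps the enolised triketone as the bis(silyl) dienol ether 12, a 1,3-bis(silyloxy)-1,3-diene whose terminal carbon is C1, and the second portion ionises the dimethyl acetal to the oxocarbenium ion at C6, which C1 attacks in an intramolecular Mukaiyama aldol-type addition; loss of methanol across C1–C6 and enolisation of the C4 carbonyl toward C5 then give the arene as its silyl ether 13, which dilute acid frees. The closest known reaction type is the one-flask enol silane formation and Mukaiyama addition to dimethyl acetals with Me3SiOTf and an amine, in the ring-closing and aromatising form in which it operates as the second bond formation of Lewis-acid [3+3] benzannulations of 1,3-bis(silyloxy)-1,3-dienes with masked 1,3-dicarbonyl electrophiles. Ring A closes in a 6-(enolendo)-exo-trig mode, with the C1=C2 enol silane inside the new ring and the C6=O+ bond outside it. No stereocentre is formed and the racemic centre at C5 becomes an aromatic carbon. The step needs closure through carbon and not through oxygen, and this is secured because C1 is the only carbon that reaches C6 through a six-membered transition state (C3 could only close a four-membered ring), because the C2 oxygen is capped by silicon, and because a ring closed through that oxygen is a mixed acetal whose vinylogous-ester ring oxygen leaves more readily than methoxide, so that it reopens and drains into the irreversible aromatisation instead of giving a 4-pyranone. The amine keeps free TfOH, the usual agent of 4-pyranone formation from 1,3,5-triketones, out of the flask, and high dilution holds back intermolecular addition.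

Step 8
Reactants: 14 [4-(benzyloxy)phenyl]{5-[3-(4-(benzyloxy)phenyl)propyl]-2,4-dihydroxyphenyl}methanone
Product: 15 [4-(benzyloxy)phenyl]{5-[3-(4-(benzyloxy)phenyl)propyl]-2-hydroxy-4-methoxyphenyl}methanone
Conditions: MeI (1.1 equiv), K2CO3 (1.1 equiv), acetone, 40 °C
Reagents that add atoms: iodomethane, CI
Why: Williamson methylation that is regioselective because the C2 hydroxyl is locked in a hydrogen bond to the ketone and is the weaker acid, while the C4 hydroxyl para to the carbonyl is ionised by K2CO3.

Step 9
Reactants: 15 [4-(benzyloxy)phenyl]{5-[3-(4-(benzyloxy)phenyl)propyl]-2-hydroxy-4-methoxyphenyl}methanone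
Product: 16 {2-hydroxy-5-[3-(4-hydroxyphenyl)propyl]-4-methoxyphenyl}(4-hydroxyphenyl)methanone
Conditions: H2 (1 atm), 10% Pd/C, EtOAc, rt
Reagents that add atoms: none
Why: Hydrogenolysis of the two benzyl aryl ethers over palladium on carbon at ambient pressure in ethyl acetate, where the electron-rich, hydrogen-bonded diaryl ketone should be reduced far more slowly than the benzylic C–O bonds are cleaved.

**Compound list**

1 | 4'-(benzyloxy)acetophenone | CC(=O)c1ccc(OCc2ccccc2)cc1 | starting material
2 | 1-[4-(benzyloxy)phenyl]butane-1,3-dione | CC(=O)CC(=O)c1ccc(OCc2ccccc2)cc1 | intermediate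
3 | 3-(4-hydroxyphenyl)propan-1-ol | OCCCc1ccc(O)cc1 | starting material
4 | 3-[4-(benzyloxy)phenyl]propan-1-ol | OCCCc1ccc(OCc2ccccc2)cc1 | intermediate
5 | 1-(benzyloxy)-4-(3-iodopropyl)benzene | ICCCc1ccc(OCc2ccccc2)cc1 | intermediate
6 | methyl 3,3-dimethoxypropanoate | COC(=O)CC(OC)OC | starting material
7 | lithium enolate of methyl 3,3-dimethoxypropanoate | COC(OC)C=C([O-])OC.[Li+] | intermediate (not isolated)
8 | methyl 5-[4-(benzyloxy)phenyl]-2-(dimethoxymethyl)pentanoate (racemic) | COC(=O)C(CCCc1ccc(OCc2ccccc2)cc1)C(OC)OC | intermediate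
9 | 5-[4-(benzyloxy)phenyl]-2-(dimethoxymethyl)-N-methoxy-N-methylpentanamide (racemic) | CON(C)C(=O)C(CCCc1ccc(OCc2ccccc2)cc1)C(OC)OC | intermediate
10 | dilithium dienolate (dianion) of 1-[4-(benzyloxy)phenyl]butane-1,3-dione | C=C([O-])C=C([O-])c1ccc(OCc2ccccc2)cc1.[Li+].[Li+] | intermediate (not isolated)
11 | 1,9-bis[4-(benzyloxy)phenyl]-6-(dimethoxymethyl)nonane-1,3,5-trione (racemic) | COC(OC)C(CCCc1ccc(OCc2ccccc2)cc1)C(=O)CC(=O)CC(=O)c1ccc(OCc2ccccc2)cc1 | intermediate
12 | 1,9-bis[4-(benzyloxy)phenyl]-6-(dimethoxymethyl)-3,5-bis(trimethylsilyloxy)nona-2,4-dien-1-one (racemic, mixture of enol silane isomers) | COC(OC)C(CCCc1ccc(OCc2ccccc2)cc1)C(O[Si](C)(C)C)=CC(O[Si](C)(C)C)=CC(=O)c1ccc(OCc2ccccc2)cc1 | intermediate (not isolated)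
13 | [4-(benzyloxy)phenyl]{5-[3-(4-(benzyloxy)phenyl)propyl]-2,4-bis(trimethylsilyloxy)phenyl}methanone | C[Si](C)(C)Oc1cc(O[Si](C)(C)C)c(C(=O)c2ccc(OCc3ccccc3)cc2)cc1CCCc1ccc(OCc2ccccc2)cc1 | intermediate (not isolated)
14 | [4-(benzyloxy)phenyl]{5-[3-(4-(benzyloxy)phenyl)propyl]-2,4-dihydroxyphenyl}methanone | Oc1cc(O)c(C(=O)c2ccc(OCc3ccccc3)cc2)cc1CCCc1ccc(OCc2ccccc2)cc1 | intermediate
15 | [4-(benzyloxy)phenyl]{5-[3-(4-(benzyloxy)phenyl)propyl]-2-hydroxy-4-methoxyphenyl}methanone | COc1cc(O)c(C(=O)c2ccc(OCc3ccccc3)cc2)cc1CCCc1ccc(OCc2ccccc2)cc1 | intermediate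
16 | {2-hydroxy-5-[3-(4-hydroxyphenyl)propyl]-4-methoxyphenyl}(4-hydroxyphenyl)methanone | COc1cc(O)c(C(=O)c2ccc(O)cc2)cc1CCCc1ccc(O)cc1 | target

**Step count**

Total steps: 9. Longest linear sequence: 8 steps (steps 2 to 9, from compound 3).

**Steps most likely to fail**

Step 7. The ring may close through the C2 oxygen onto C6 and then lose methanol to a 4-pyranone, or C–C bond formation may take place between molecules and give oligomers. The fallback sets out from 11 and accepts the oxygen closure on purpose. Treatment of 11 with catalytic p-TsOH in methanol at rt should give the 4-pyranone 2-{2-[4-(benzyloxy)phenyl]-2-oxoethyl}-5-{3-[4-(benzyloxy)phenyl]propyl}-4H-pyran-4-one F1 by the standard acid cyclisation of a masked 3,5-diketo aldehyde. KOH in aqueous methanol should then open the pyranone by conjugate addition of hydroxide at C6, and the released tricarbonyl chain should reclose by aldol condensation of C1 onto C6. This is the classical base-induced conversion of 4-pyranones through open-chain polyketones into resorcinols. The fallback returns to the route at 14.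

Step 4. The ester enolate may lose methoxide (β-elimination to a β-methoxyacrylate) faster than it is alkylated by the unactivated primary iodide. The fallback sets out from 5 and installs the formyl carbon after the chain is in place:
- Alkylation of dimethyl malonate with 5 (NaH, DMF) should give dimethyl 2-{3-[4-(benzyloxy)phenyl]propyl}malonate F2.
- Krapcho decarboxylation (LiCl, wet DMSO, 150 °C) should give methyl 5-[4-(benzyloxy)phenyl]pentanoate F3.
- Claisen formylation (LiN(i-Pr)2, THF, −78 °C, then methyl formate) should give methyl 5-[4-(benzyloxy)phenyl]-2-formylpentanoate F4.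
- Acetalisation with HC(OMe)3 in methanol and catalytic p-TsOH returns to the route at 8.

Step 6. The dianion may act as a base toward the hindered α-branched amide instead of adding to its carbonyl, and the triketone may cyclise or decompose on acidic work-up or silica. Crude 11 is therefore filtered through neutral silica and used at once. The fallback sets out from 9 and replaces the acylation by an aldol addition and oxidation:
- Reduction of 9 with i-Bu2AlH (THF, −78 °C) should give 5-[4-(benzyloxy)phenyl]-2-(dimethoxymethyl)pentanal F5.
- Addition of the dianion 10 to F5 at −78 °C should give 1,9-bis[4-(benzyloxy)phenyl]-6-(dimethoxymethyl)-5-hydroxynonane-1,3-dione F6 as a mixture of diastereomers.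
- Oxidation of F6 with Dess–Martin periodinane (CH2Cl2, NaHCO3) returns to the route at 11.

**Further compounds**

F1 | step 7 | 2-{2-[4-(benzyloxy)phenyl]-2-oxoethyl}-5-{3-[4-(benzyloxy)phenyl]propyl}-4H-pyran-4-one | O=C(Cc1cc(=O)c(CCCc2ccc(OCc3ccccc3)cc2)co1)c1ccc(OCc2ccccc2)cc1
F2 | step 4 | dimethyl 2-{3-[4-(benzyloxy)phenyl]propyl}malonate | COC(=O)C(CCCc1ccc(OCc2ccccc2)cc1)C(=O)OC
F3 | step 4 | methyl 5-[4-(benzyloxy)phenyl]pentanoate | COC(=O)CCCCc1ccc(OCc2ccccc2)cc1
F4 | step 4 | methyl 5-[4-(benzyloxy)phenyl]-2-formylpentanoate (racemic, in equilibrium with its enol) | COC(=O)C(C=O)CCCc1ccc(OCc2ccccc2)cc1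
F5 | step 6 | 5-[4-(benzyloxy)phenyl]-2-(dimethoxymethyl)pentanal (racemic) | COC(OC)C(C=O)CCCc1ccc(OCc2ccccc2)cc1
F6 | step 6 | 1,9-bis[4-(benzyloxy)phenyl]-6-(dimethoxymethyl)-5-hydroxynonane-1,3-dione (mixture of diastereomers) | COC(OC)C(CCCc1ccc(OCc2ccccc2)cc1)C(O)CC(=O)CC(=O)c1ccc(OCc2ccccc2)cc1
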